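**Retrosynthetic overview**

1. Germacrane numbering is used: C1 ketone, C2=C3 furanone enol ether, C4=C5 olefin (C15 = CH2OAc), C6 lactone carbinol, C7, C8 (angelate), C9, C10 (quaternary, methyl C14), C11=C13 methylene, C12 lactone carbonyl. The target is the C8 angelate of the corresponding C8 alcohol.
2. The C8 alcohol is disconnected at C7–C8, a bond that lies only in the nine-membered oxonine ring (C3, C4, C5, C6, C7, C8, C9, C10 and the ether oxygen). The enabling feature is the unit C13=C11–C7–C8–OH: the exo-methylene of the lactone ring and the carbinol of the nine-membered ring form a homoallylic alcohol, the transposed adduct of a C8 aldehyde and the allyl metal of a 3-(bromomethyl)butenolide (C7=C11, C13–Br).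
3. The aldehyde/allyl bromide precursor comes from a butenolide (ring-closing metathesis of a C6 acrylate ester), which comes from the 3(2H)-furanone (gold-catalysed cyclisation of a hydroxy-ynone), which comes from a Sonogashira coupling (C3–C4) of a terminal alkyne with a (Z)-vinyl iodide.
4. The alkyne (C8–C10, C1–C3, C14) comes from (R)-citramalic acid, which supplies C10. The vinyl iodide (C4–C7, C15) comes from acrolein and 4-methoxybenzyl propargyl ether; C6 is set by asymmetric alkynylation and the olefin geometry by hydroxyl-directed hydroalumination/iodination.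
5. Ring order: furanone (step 12), butenolide (step 15), nine-membered oxonine (step 19, which also turns the butenolide into the α-methylene-γ-butyrolactone and sets C7 and C8).

Key step: step 19

Assumptions: 4-methoxybenzyl propargyl ether is taken as purchasable (otherwise one step from propargyl alcohol and PMBCl); the (R,R)-ProPhenol ligand is assumed to give the (S)-carbinol in step 6, to be confirmed by Mosher ester analysis and the ligand enantiomer exchanged if the sense is opposite.

**Route**

Step 1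
Reactants: 1 (R)-citramalic acid
Product: 2 2-[(4R)-2,2,4-trimethyl-5-oxo-1,3-dioxolan-4-yl]acetic acid
Conditions: Me2C(OMe)2, TsOH·H2O (cat.), rt
Reagents that add atoms: 2,2-dimethoxypropane, COC(C)(C)OC
Why: Acid-catalysed transacetalisation ties the α-hydroxy acid into a five-membered dioxolanone (as with malic acid) and leaves the CH2CO2H arm free, without touching the stereocenter.

Step 2
Reactants: 2 2-[(4R)-2,2,4-trimethyl-5-oxo-1,3-dioxolan-4-yl]acetic acid
Product: 4 (3R)-3-hydroxy-3-methyloxolan-2-one, via hydroxyethyl dioxolanone 3 (not isolated)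
Conditions: BH3·SMe2, THF, 0 °C → rt; MeOH; then TsOH·H2O (cat.), CH2Cl2, rt
Reagents that add atoms: none
Why: Borane reduces the free carboxylic acid chemoselectively beside the dioxolanone, and acid-catalysed translactonisation of 3 then expels acetone to give the γ-lactone (chemoselective borane reduction followed by lactonisation).

Step 3
Reactants: 4 (3R)-3-hydroxy-3-methyloxolan-2-one
Product: 5 (3R)-3-methyloxolane-2,3-diol (lactol, anomer mixture)
Conditions: i-Bu2AlH (2.2 equiv), CH2Cl2, −78 °C; aq. KNaC4H4O6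
Reagents that add atoms: none
Why: Partial hydride reduction of a γ-lactone stops at the lactol because the tetrahedral aluminium hemiacetal is stable at −78 °C.

Step 4
Reactants: 5 (3R)-3-methyloxolane-2,3-diol; 6 ethynylmagnesium bromide
Product: 7 (3R)-3-methylhex-5-yne-1,3,4-triol (C4 epimer mixture)
Conditions: HC≡CMgBr (4 equiv), THF, 0 °C → rt; aq. NH4Cl
Reagents that add atoms: none
Why: Grignard addition to the open hydroxy-aldehyde form of the lactol gives the propargylic alcohol; the new carbinol is an inconsequential epimer mixture because it is oxidised in step 12.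

Step 5
Reactants: 7 (3R)-3-methylhex-5-yne-1,3,4-triol
Product: 8 (3R)-1-[(tert-butyldimethylsilyl)oxy]-3-methylhex-5-yne-3,4-diol (C4 epimers)
Conditions: TBSCl (1.05 equiv), imidazole, CH2Cl2, 0 °C
Reagents that add atoms: tert-butyldimethylsilyl chloride, CC(C)(C)[Si](C)(C)Cl
Why: Silylation is selective for the primary hydroxyl over the secondary propargylic and tertiary hydroxyls on steric grounds.

Step 6
Reactants: 9 acrolein; 10 4-methoxybenzyl propargyl ether
Product: 11 (3S)-6-[(4-methoxybenzyl)oxy]hex-1-en-4-yn-3-ol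
Conditions: (R,R)-ProPhenol (20 mol%), Me2Zn, Ph3PO (40 mol%), toluene, 4 °C
Reagents that add atoms: none
Why: Zinc–ProPhenol-catalysed asymmetric alkynylation of an α,β-unsaturated aldehyde, in which the dinuclear zinc catalyst holds aldehyde and zinc alkynylide and sets the C6 carbinol by catalyst control.

Step 7
Reactants: 11 (3S)-6-[(4-methoxybenzyl)oxy]hex-1-en-4-yn-3-ol
Product: 13 (3S,4Z)-5-iodo-6-[(4-methoxybenzyl)oxy]hexa-1,4-dien-3-ol, via cyclic vinylalanate 12 (not isolated)
Conditions: NaAlH2(OCH2CH2OMe)2 (Red-Al), THF, 0 °C → rt; then EtOAc, I2, −78 → 0 °C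
Reagents that add atoms: iodine, II
Why: Hydroxyl-directed trans-hydroalumination of the propargylic alcohol puts aluminium on the distal alkyne carbon in a five-membered alanate, and iodinolysis with retention gives the vinyl iodide with iodine cis to the carbinol carbon, the isolated vinyl group being inert.

Step 8
Reactants: 14 ethyl 2-(hydroxymethyl)acrylate
Product: 15 ethyl 2-{[(tert-butyldimethylsilyl)oxy]methyl}acrylate
Conditions: TBSCl, imidazole, CH2Cl2, 0 °C → rt
Reagents that add atoms: tert-butyldimethylsilyl chloride, CC(C)(C)[Si](C)(C)Cl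
Why: Standard silylation of a primary allylic alcohol.

Step 9
Reactants: 15 ethyl 2-{[(tert-butyldimethylsilyl)oxy]methyl}acrylate
Product: 16 2-{[(tert-butyldimethylsilyl)oxy]methyl}acrylic acid
Conditions: LiOH·H2O, THF/H2O, 0 °C → rt; then aq. HCl to pH 4
Reagents that add atoms: lithium hydroxide, [Li+].[OH-]
Why: Saponification of the ethyl ester, which the primary TBS ether survives under these mild conditions.

Step 10
Reactants: 13 (3S,4Z)-5-iodo-6-[(4-methoxybenzyl)oxy]hexa-1,4-dien-3-ol; 16 2-{[(tert-butyldimethylsilyl)oxy]methyl}acrylic acid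
Product: 17 (3S,4Z)-5-iodo-6-[(4-methoxybenzyl)oxy]hexa-1,4-dien-3-yl 2-{[(tert-butyldimethylsilyl)oxy]methyl}acrylate
Conditions: DCC, DMAP (cat.), CH2Cl2, 0 °C → rt
Reagents that add atoms: none
Why: Steglich esterification of the secondary alcohol, with retention at C6 because no bond to the stereocenter is broken.

Step 11
Reactants: 17 (3S,4Z)-5-iodo-6-[(4-methoxybenzyl)oxy]hexa-1,4-dien-3-yl 2-{[(tert-butyldimethylsilyl)oxy]methyl}acrylate; 8 (3R)-1-[(tert-butyldimethylsilyl)oxy]-3-methylhex-5-yne-3,4-diol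
Product: 18 (3S,4E,9R)-11-[(tert-butyldimethylsilyl)oxy]-8,9-dihydroxy-5-{[(4-methoxybenzyl)oxy]methyl}-9-methylundeca-1,4-dien-6-yn-3-yl 2-{[(tert-butyldimethylsilyl)oxy]methyl}acrylate (C8 epimers)
Conditions: Pd(PPh3)2Cl2 (5 mol%), CuI (10 mol%), Et3N, THF, rt
Reagents that add atoms: none
Why: Sonogashira coupling, in which oxidative addition of zerovalent palladium into the vinyl C–I bond should be much faster than ionisation of the allylic ester and the olefin geometry is retained, placing the alkyne (C3) cis to C6.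

Step 12
Reactants: 18 the enyne diol of step 11
Product: 20 (3S,4Z)-5-[(2R)-2-{2-[(tert-butyldimethylsilyl)oxy]ethyl}-2-methyl-3-oxo-2,3-dihydrofuran-5-yl]-6-[(4-methoxybenzyl)oxy]hexa-1,4-dien-3-yl 2-{[(tert-butyldimethylsilyl)oxy]methyl}acrylate, via ynone 19 (not isolated)
Conditions: MnO2, CH2Cl2, rt; filter; then (4-CF3C6H4)3PAuCl (5 mol%), AgOTf (5 mol%), toluene, rt
Reagents that add atoms: none
Why: MnO2 oxidises only the activated propargylic alcohol, and cationic gold then activates the ynone for 5-endo-dig attack of the tertiary hydroxyl and protodeauration (the known gold-catalysed cyclisation of γ-hydroxyalkynones to 3(2H)-furanones), with C10 untouched.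

Step 13
Reactants: 20 the furanone PMB ether of step 12
Product: 21 (3S,4Z)-5-[(2R)-2-{2-[(tert-butyldimethylsilyl)oxy]ethyl}-2-methyl-3-oxo-2,3-dihydrofuran-5-yl]-6-hydroxyhexa-1,4-dien-3-yl 2-{[(tert-butyldimethylsilyl)oxy]methyl}acrylate
Conditions: DDQ, CH2Cl2/pH 7 buffer, 0 °C → rt
Reagents that add atoms: none
Why: Oxidative PMB cleavage by DDQ (hydride abstraction to the oxocarbenium ion and hydrolysis), to which silyl ethers, esters and the electron-poor dienone are inert.

Step 14
Reactants: 21 the C15 alcohol of step 13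
Product: 22 (3S,4Z)-6-acetoxy-5-[(2R)-2-{2-[(tert-butyldimethylsilyl)oxy]ethyl}-2-methyl-3-oxo-2,3-dihydrofuran-5-yl]hexa-1,4-dien-3-yl 2-{[(tert-butyldimethylsilyl)oxy]methyl}acrylate
Conditions: Ac2O, pyridine, CH2Cl2, 0 °C → rt
Reagents that add atoms: acetic anhydride, CC(=O)OC(C)=O
Why: Acetylation of the primary allylic alcohol under weakly basic conditions that do not enolise the C6–H.

Step 15
Reactants: 22 the C15 acetate of step 14
Product: 23 (5R)-5-{(1Z)-3-acetoxy-2-[(2R)-2-{2-[(tert-butyldimethylsilyl)oxy]ethyl}-2-methyl-3-oxo-2,3-dihydrofuran-5-yl]prop-1-en-1-yl}-3-{[(tert-butyldimethylsilyl)oxy]methyl}furan-2(5H)-one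
Conditions: second-generation Hoveyda–Grubbs catalyst (10 mol%), toluene (5 mM), 80 °C
Reagents that add atoms: none
Why: Ring-closing metathesis of the terminal vinyl group with the 1,1-disubstituted acrylate closes the five-membered butenolide, the other alkenes being trisubstituted and conjugated and hence unreactive, and C6 is untouched.

Step 16
Reactants: 23 the bis-silylated butenolide of step 15
Product: 24 (5R)-5-{(1Z)-3-acetoxy-2-[(2R)-2-(2-hydroxyethyl)-2-methyl-3-oxo-2,3-dihydrofuran-5-yl]prop-1-en-1-yl}-3-(hydroxymethyl)furan-2(5H)-one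
Conditions: HF·pyridine, pyridine, THF, 0 °C → rt
Reagents that add atoms: none
Why: Fluoride cleavage of both primary TBS ethers under buffered, non-basic conditions that spare the acetate and avoid enolisation of the now acidic butenolide γ-hydrogen at C6.

Step 17
Reactants: 24 the diol of step 16
Product: 25 (5R)-5-{(1Z)-3-acetoxy-2-[(2R)-2-(2-hydroxyethyl)-2-methyl-3-oxo-2,3-dihydrofuran-5-yl]prop-1-en-1-yl}-3-(bromomethyl)furan-2(5H)-one
Conditions: NBS, Me2S, CH2Cl2, −20 → 0 °C
Reagents that add atoms: N-bromosuccinimide, O=C1CCC(=O)N1Br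
Why: Corey–Kim halogenation, in which bromide displaces the alkoxysulfonium group only at the allylic position while the saturated primary alcohol is returned unchanged on work-up.

Step 18
Reactants: 25 the allylic bromide of step 17
Product: 26 (5R)-5-{(1Z)-3-acetoxy-2-[(2R)-2-methyl-3-oxo-2-(2-oxoethyl)-2,3-dihydrofuran-5-yl]prop-1-en-1-yl}-3-(bromomethyl)furan-2(5H)-one
Conditions: Dess–Martin periodinane, CH2Cl2, 0 °C → rt
Reagents that add atoms: none
Why: Dess–Martin oxidation under neutral conditions, chosen because base could open the furanone of the β-alkoxy aldehyde by E1cB elimination and would attack the allylic bromide.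

Step 19
Reactants: 26 the aldehyde/allylic bromide of step 18
Product: 28 (4Z,6R,7R,8S,10R)-15-acetoxy-8-hydroxy-1-oxo-3,10-epoxygermacra-2,4,11(13)-trien-12,6-olide, via allylchromium dichloride 27 (not isolated)
Conditions: CrCl2 (10 equiv), THF, rt, slow addition of 26 (final 2 mM); aq. NH4Cl
Reagents that add atoms: none
Why: Two equivalents of CrCl2 reduce the allylic C–Br bond to the allyl species 27 of trivalent chromium, which adds to the tethered aldehyde through a closed six-membered chair transition state with allylic transposition (SE2'), so that the new bond forms at the butenolide β-carbon C7 and the ring double bond moves out to C11=C13. The closest known reactions are the intermolecular chromium- or zinc-mediated allylation of aldehydes with 3-(bromomethyl)furan-2(5H)-ones, which gives β-(hydroxyalkyl)-α-methylene-γ-butyrolactones, and the intramolecular Nozaki–Hiyama allylations used to close medium and large carbocycles. The nine-membered oxonine ring (C3–C4–C5–C6–C7–C8–C9–C10–O) is the only ring closed, by C7–C8 bond formation in a 9-exo-trig attack on the aldehyde. C7 should be set by C6: the tether leaves C6 on one face of the planar butenolide and should deliver the aldehyde to the opposite face, anti to the C6–C5 bond (a staggered C5–C6–C7–C8 torsion instead of a nearly eclipsed one), giving the trans-fused lactone; C8 should be set by the chair, where the ring-fixed allyl geometry (C6 trans to the CH2Cr carbon, an E-crotyl analogue) and an equatorial C9 chain give the anti (7R,8S) relation. The step needs γ- over α-attack of the allyl metal, ring closure over oligomerisation and tolerance of dienone, acetate, lactone and the base-labile C6–H; the closed transition state, slow addition at high dilution and the mild, non-basic, aldehyde-selective chromium reagent should secure these.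

Step 20
Reactants: 28 the C8 alcohol of step 19; 29 angelic acid
Product: 30 (4Z,6R,7R,8S,10R)-15-acetoxy-8-angeloyloxy-1-oxo-3,10-epoxygermacra-2,4,11(13)-trien-12,6-olide (CNP0122132.1)
Conditions: 29, 2,4,6-Cl3C6H2COCl, Et3N, toluene, rt; then 28, 80 °C
Reagents that add atoms: none
Why: Yamaguchi-type mixed-anhydride acylation without DMAP, the established way to make angelates of hindered secondary alcohols without Z to E isomerisation to the tiglate, with retention at C8.

**Compound list**

1 | (R)-citramalic acid, (2R)-2-hydroxy-2-methylbutanedioic acid | C[C@@](O)(CC(=O)O)C(=O)O | starting material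
2 | 2-[(4R)-2,2,4-trimethyl-5-oxo-1,3-dioxolan-4-yl]acetic acid | C[C@]1(CC(=O)O)OC(C)(C)OC1=O | intermediate
3 | (5R)-5-(2-hydroxyethyl)-2,2,5-trimethyl-1,3-dioxolan-4-one | C[C@]1(CCO)OC(C)(C)OC1=O | intermediate
4 | (3R)-3-hydroxy-3-methyloxolan-2-one | C[C@@]1(O)CCOC1=O | intermediate
5 | (3R)-3-methyloxolane-2,3-diol (anomer mixture) | C[C@@]1(O)CCOC1O | intermediate
6 | ethynylmagnesium bromide | C#C[Mg]Br | starting material
7 | (3R)-3-methylhex-5-yne-1,3,4-triol (C4 epimers) | C[C@@](O)(CCO)C(O)C#C | intermediate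
8 | (3R)-1-[(tert-butyldimethylsilyl)oxy]-3-methylhex-5-yne-3,4-diol (C4 epimers) | C[C@@](O)(CCO[Si](C)(C)C(C)(C)C)C(O)C#C | intermediate
9 | acrolein | C=CC=O | starting material
10 | 4-methoxybenzyl propargyl ether | C#CCOCc1ccc(OC)cc1 | starting material
11 | (3S)-6-[(4-methoxybenzyl)oxy]hex-1-en-4-yn-3-ol | C=C[C@H](O)C#CCOCc1ccc(OC)cc1 | intermediate
12 | sodium vinylalanate of 11 (five-membered 1,2-oxaaluminole C6–O–Al–C4=C5, two 2-methoxyethoxy groups on Al) | C=C[C@@H]1O[Al-](OCCOC)(OCCOC)C(COCc2ccc(OC)cc2)=C1.[Na+] | intermediate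
13 | (3S,4Z)-5-iodo-6-[(4-methoxybenzyl)oxy]hexa-1,4-dien-3-ol | C=C[C@H](O)/C=C(\I)COCc1ccc(OC)cc1 | intermediate
14 | ethyl 2-(hydroxymethyl)acrylate | C=C(CO)C(=O)OCC | starting material
15 | ethyl 2-{[(tert-butyldimethylsilyl)oxy]methyl}acrylate | C=C(CO[Si](C)(C)C(C)(C)C)C(=O)OCC | intermediate
16 | 2-{[(tert-butyldimethylsilyl)oxy]methyl}acrylic acid | C=C(CO[Si](C)(C)C(C)(C)C)C(=O)O | intermediate
17 | (3S,4Z)-5-iodo-6-[(4-methoxybenzyl)oxy]hexa-1,4-dien-3-yl 2-{[(tert-butyldimethylsilyl)oxy]methyl}acrylate | C=C[C@H](OC(=O)C(=C)CO[Si](C)(C)C(C)(C)C)/C=C(\I)COCc1ccc(OC)cc1 | intermediate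
18 | (3S,4E,9R)-11-[(tert-butyldimethylsilyl)oxy]-8,9-dihydroxy-5-{[(4-methoxybenzyl)oxy]methyl}-9-methylundeca-1,4-dien-6-yn-3-yl 2-{[(tert-butyldimethylsilyl)oxy]methyl}acrylate (C8 epimers) | C=C[C@H](OC(=O)C(=C)CO[Si](C)(C)C(C)(C)C)/C=C(/COCc1ccc(OC)cc1)C#CC(O)[C@](C)(O)CCO[Si](C)(C)C(C)(C)C | intermediate
19 | (3S,4E,9R)-11-[(tert-butyldimethylsilyl)oxy]-9-hydroxy-5-{[(4-methoxybenzyl)oxy]methyl}-9-methyl-8-oxoundeca-1,4-dien-6-yn-3-yl 2-{[(tert-butyldimethylsilyl)oxy]methyl}acrylate (ynone) | C=C[C@H](OC(=O)C(=C)CO[Si](C)(C)C(C)(C)C)/C=C(/COCc1ccc(OC)cc1)C#CC(=O)[C@](C)(O)CCO[Si](C)(C)C(C)(C)C | intermediate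
20 | (3S,4Z)-5-[(2R)-2-{2-[(tert-butyldimethylsilyl)oxy]ethyl}-2-methyl-3-oxo-2,3-dihydrofuran-5-yl]-6-[(4-methoxybenzyl)oxy]hexa-1,4-dien-3-yl 2-{[(tert-butyldimethylsilyl)oxy]methyl}acrylate | C=C[C@H](OC(=O)C(=C)CO[Si](C)(C)C(C)(C)C)/C=C(/COCc1ccc(OC)cc1)C2=CC(=O)[C@@](C)(CCO[Si](C)(C)C(C)(C)C)O2 | intermediate
21 | (3S,4Z)-5-[(2R)-2-{2-[(tert-butyldimethylsilyl)oxy]ethyl}-2-methyl-3-oxo-2,3-dihydrofuran-5-yl]-6-hydroxyhexa-1,4-dien-3-yl 2-{[(tert-butyldimethylsilyl)oxy]methyl}acrylate | C=C[C@H](OC(=O)C(=C)CO[Si](C)(C)C(C)(C)C)/C=C(/CO)C1=CC(=O)[C@@](C)(CCO[Si](C)(C)C(C)(C)C)O1 | intermediate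
22 | (3S,4Z)-6-acetoxy-5-[(2R)-2-{2-[(tert-butyldimethylsilyl)oxy]ethyl}-2-methyl-3-oxo-2,3-dihydrofuran-5-yl]hexa-1,4-dien-3-yl 2-{[(tert-butyldimethylsilyl)oxy]methyl}acrylate | C=C[C@H](OC(=O)C(=C)CO[Si](C)(C)C(C)(C)C)/C=C(/COC(C)=O)C1=CC(=O)[C@@](C)(CCO[Si](C)(C)C(C)(C)C)O1 | intermediate
23 | (5R)-5-{(1Z)-3-acetoxy-2-[(2R)-2-{2-[(tert-butyldimethylsilyl)oxy]ethyl}-2-methyl-3-oxo-2,3-dihydrofuran-5-yl]prop-1-en-1-yl}-3-{[(tert-butyldimethylsilyl)oxy]methyl}furan-2(5H)-one | CC(C)(C)[Si](C)(C)OCC1=C[C@H](OC1=O)/C=C(/COC(C)=O)C2=CC(=O)[C@@](C)(CCO[Si](C)(C)C(C)(C)C)O2 | intermediate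
24 | (5R)-5-{(1Z)-3-acetoxy-2-[(2R)-2-(2-hydroxyethyl)-2-methyl-3-oxo-2,3-dihydrofuran-5-yl]prop-1-en-1-yl}-3-(hydroxymethyl)furan-2(5H)-one | OCC1=C[C@H](OC1=O)/C=C(/COC(C)=O)C2=CC(=O)[C@@](C)(CCO)O2 | intermediate
25 | (5R)-5-{(1Z)-3-acetoxy-2-[(2R)-2-(2-hydroxyethyl)-2-methyl-3-oxo-2,3-dihydrofuran-5-yl]prop-1-en-1-yl}-3-(bromomethyl)furan-2(5H)-one | BrCC1=C[C@H](OC1=O)/C=C(/COC(C)=O)C2=CC(=O)[C@@](C)(CCO)O2 | intermediate
26 | (5R)-5-{(1Z)-3-acetoxy-2-[(2R)-2-methyl-3-oxo-2-(2-oxoethyl)-2,3-dihydrofuran-5-yl]prop-1-en-1-yl}-3-(bromomethyl)furan-2(5H)-one | BrCC1=C[C@H](OC1=O)/C=C(/COC(C)=O)C2=CC(=O)[C@@](C)(CC=O)O2 | intermediate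
27 | allylchromium dichloride of 26 (CrCl2 on the C13 methylene of the butenolide) | Cl[Cr](Cl)CC1=C[C@H](OC1=O)/C=C(/COC(C)=O)C2=CC(=O)[C@@](C)(CC=O)O2 | intermediate
28 | (4Z,6R,7R,8S,10R)-15-acetoxy-8-hydroxy-1-oxo-3,10-epoxygermacra-2,4,11(13)-trien-12,6-olide | C=C1C(=O)O[C@@H]2/C=C(/COC(C)=O)C3=CC(=O)[C@@](C)(C[C@H](O)[C@@H]12)O3 | intermediate
29 | angelic acid, (2Z)-2-methylbut-2-enoic acid | C/C=C(/C)C(=O)O | starting material
30 | (4Z,6R,7R,8S,10R)-15-acetoxy-8-angeloyloxy-1-oxo-3,10-epoxygermacra-2,4,11(13)-trien-12,6-olide (CNP0122132.1) | C=C1C(=O)O[C@@H]2/C=C(/COC(C)=O)C3=CC(=O)[C@@](C)(C[C@H](OC(=O)/C(C)=C\C)[C@@H]12)O3 | target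

**Step count and risks**

Total step count: 20. Longest linear sequence: 15 steps (steps 1–5, then 11–20).

Steps most likely to fail:

1. Step 19. The ring closure may pass through the alternative chair with the C9 chain axial, so that control at the carbinol carbon C8 is lost; slow closure of the medium ring may also let intermolecular allylation compete. Fallback: setting out from 26, the same closure would then give mainly the C8 epimer, (4Z,6R,7R,8R,10R)-15-acetoxy-8-hydroxy-1-oxo-3,10-epoxygermacra-2,4,11(13)-trien-12,6-olide F1. F1 would be esterified with 29 under Mitsunobu conditions (PPh3, DIAD, toluene, 0 °C → rt), which should form the angelate with inversion at C8 and so rejoin the route at 30.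

2. Step 11. Zerovalent palladium may ionise the bis-allylic acrylate ester in competition with oxidative addition into the C–I bond, with loss or migration of the C6 oxygen function. Fallback: setting out from 13, which carries no allylic ester, and 8, the Sonogashira coupling (Pd(PPh3)2Cl2, CuI, Et3N, THF, rt) would give (3S,4E,9R)-11-[(tert-butyldimethylsilyl)oxy]-5-{[(4-methoxybenzyl)oxy]methyl}-9-methylundeca-1,4-dien-6-yne-3,8,9-triol F2. Site-selective Steglich esterification of its least hindered, bis-allylic hydroxyl with 16 (DCC, cat. DMAP, CH2Cl2, −20 °C) would return to the route at 18.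

3. Step 6. Acrolein may polymerise under the zinc alkynylide conditions, or the facial discrimination of this small enal may be poor.

Further compounds
F1 | step 19 | (4Z,6R,7R,8R,10R)-15-acetoxy-8-hydroxy-1-oxo-3,10-epoxygermacra-2,4,11(13)-trien-12,6-olide | C=C1C(=O)O[C@@H]2/C=C(/COC(C)=O)C3=CC(=O)[C@@](C)(C[C@@H](O)[C@@H]12)O3
F2 | step 11 | (3S,4E,9R)-11-[(tert-butyldimethylsilyl)oxy]-5-{[(4-methoxybenzyl)oxy]methyl}-9-methylundeca-1,4-dien-6-yne-3,8,9-triol (C8 epimers) | C=C[C@H](O)/C=C(/COCc1ccc(OC)cc1)C#CC(O)[C@](C)(O)CCO[Si](C)(C)C(C)(C)C
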